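## Structural features

The target (9) is a bichalcone of four benzene rings and no stereocentres. Ring A (a 2-hydroxy-4-methoxy-5-aryloxybenzoyl unit, numbered from the ketone-bearing carbon C1) and ring C (a 2-hydroxy-4-aryloxybenzoyl unit) are joined by one diaryl ether oxygen between C5 of ring A and C4 of ring C. Each of these rings carries at C1 an (E)-3-(4-hydroxyphenyl)prop-2-enoyl chain, ending in ring B on the ring A side and ring D on the ring C side. The only stereochemical elements are the two E enone double bonds, which are the thermodynamically favoured isomers and stand next to no stereocentre. The fragile parts are the two 2-hydroxyaryl enones, which can close to flavanones under acid or mild base and to flavones or aurones under oxidants, the two Michael-acceptor double bonds, and four oxidisable phenols beside a single methyl ether at C4 of ring A. The difficulty is therefore not the carbon skeleton but the unsymmetrical oxygen pattern around the ether link and the need to keep one oxygen methylated and four free without exposing a 2-hydroxychalcone to cyclising conditions. The key step uses the fact that the C2–OH groups of ring A and of ring C both lie ortho to the C1 ketone carbons. Each ketone oxygen can steer a metal to exactly these C2–H bonds, so both oxygens can be added last to a bis-chalcone assembled from non-hydroxylated acetophenones.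

## Logic of the disconnections

9 to 8. The two acyl–oxygen bonds of the esters on rings B and D are cut. The free 4-hydroxyphenyl groups could not pass through an acidic, oxidising step, and an ester both masks them and withdraws electron density from rings B and D. The gain is that the last step is a plain deprotection. The demand is that ester cleavage must leave the two chelated 2-hydroxy enones and both E alkenes untouched.

8 to 6 (through 7). The C2–O bonds of ring A and ring C are cut. This removes every ortho phenol from the earlier chemistry: 6 contains one methyl ether, one diaryl ether and two esters, needs no phenol differentiation, and its enones can be built without chelated hydroxyls nearby. The demand on the forward step is heavy. Oxygenation must occur twice, at C2 and not C6 of ring A, once per ring, and without harm to two enones and two aryl esters.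

6 to 3 and 5. The two Cα=Cβ double bonds are cut by retro-aldol condensation. Both chalcone arms come from the same aldehyde, so one operation builds both, and the E geometry follows from thermodynamic dehydration. Since 5 already carries the base-labile ester, the forward condensation must be run under non-basic conditions and must go to completion on both methyl ketones.

5 to 4. The acyl–oxygen bond of the ester is cut. Placing the ester on the aldehyde before the condensation avoids condensing a phenoxide-deactivated aldehyde under base and avoids handling a poorly soluble bis-phenol. The forward step is a simple O-acylation.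

3 to 1 and 2. The aryl ether bond at C4 of ring C is cut. The para acetyl group of 2 activates its fluoride for addition–elimination, and the single phenol of 1 already sits meta to the acetyl and ortho to the methoxy group, which fixes the C4/C5 pattern of ring A at the outset. The forward step must tolerate two enolisable methyl ketones under hot carbonate.

## Other disconnections considered

Alternative 1: Ring A is taken apart across C1–C2 and C5–C6. One fragment is the 1,1-bis(trimethylsilyloxy)-3-methoxy-4-aryloxybutadiene A1, which holds C2–C5 and the whole of ring C in masked form (ketone as dioxolane, phenol as MOM ether). The other is the cross-conjugated enynone A2, which holds C1, C6 and the ring B enone.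
- Forward step: a Diels–Alder reaction would join the electron-rich terminus C5 to the alkyne β-carbon C6 and the ketene acetal carbon C2 to C1. The 1,4-cyclohexadiene would aromatise by expelling one silyloxy group with the C5 hydrogen, and hydrolysis of the remaining silyl ether would leave the chelated C2 phenol of A3.
- In favour: the polarity match fixes all four ring A substituents, so the C2-versus-C6 question, which the chosen plan settles only by steric and electronic bias, does not arise. On regiochemical certainty this alternative is the better one, and it needs no oxidant.
- Against: A1 is a moisture-sensitive, tetra-oxygenated diene with a hindered heteroatom-bearing terminus, and its preparation needs a separately protected ring C phenol. A2 offers a second dienophilic π bond. After A3 the dioxolane must be opened, the second chalcone built, and two MOM ethers removed with acid beside two 2-hydroxychalcones.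
- Comparison: structurally it constructs a benzene ring that can be bought with the right methoxy/oxygen pattern. Mechanistically it is more predictable than a C–H activation. In step economy it is far behind, at well over ten operations against five.

Alternative 2: Both C(=O)–Cα bonds are cut, leading to the bis-salicylaldehyde A4 and two equivalents of the silyl-protected aryl alkyne A5.
- Forward step: with [RhCl(cod)]2, dppf and Na2CO3, each phenoxide would assist insertion of monovalent rhodium into the neighbouring aldehyde C–H bond. Syn addition of acyl and hydride across the alkyne, with the acyl on the terminal carbon, would give both E enones of A6.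
- In favour: the chelating phenols are present from the start and serve as directing groups, the mirror image of the chosen logic. The step is redox-neutral and atom-economical, and no oxidant or strong acid meets an enone or a phenol. Fluoride removal of the silyl ethers from A6 is gentler than ester methanolysis. On functional-group safety of the end game it is the better plan, and in convergence it is the equal.
- Against: the regiochemistry of addition to a terminal aryl alkyne (linear versus branched enone) would have to be controlled twice. Decarbonylation of the acyl–rhodium species and conjugate addition of the free phenoxide to the new enone under carbonate are further concerns. A4 is not a catalogue compound, and making it needs two differently substituted salicylaldehydes and a protected ether coupling.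
- Comparison: structurally both plans add the last pieces to a preformed diaryl ether. Mechanistically both rest on carbonyl/phenol chelation to a late transition metal. In step economy this route would be comparable or one to two steps longer, because of A4.

Alternative 3: Ring A is opened at C1–C6 to the linear 1,3,5-triketone A7, which bears the ring C aryloxy group at the future C5 and a dimethyl acetal as the future C6.
- Forward step: mild acid would unmask the aldehyde, the doubly activated C1 methylene would condense with it, and dehydration and enolisation would give the resorcinol-type ring A of A8.
- In favour: the position of every ring A oxygen is written into the chain, so there is no site-selectivity question, and on that point it is the better plan. It is free of transition metals and oxidants. The later O-methylation of the non-chelated C4 phenol should be as selective as anything in the chosen plan.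
- Against: A7 is a poly-enolised, acid- and base-sensitive chain that calls for polyanion acylation chemistry. Its folding competes with 4-pyranone formation by oxygen cyclisation and with aldol closure through the other methylene. After A8 there remain a selective methylation, a second aldol condensation on the ring C methyl ketone with a protected form of 4, and removal of allyl ethers.
- Comparison: structurally it rebuilds a ring that is commercially available. Mechanistically it relies on classical carbonyl chemistry with several competing cyclisation modes, against one directed C–H activation with one main selectivity issue. In step economy it is clearly the longer route.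

Key step: step 4

Remarks on the chemistry (before the steps):
- Ring A is numbered C1 (ketone-bearing), C2 (H in 6, OH in 8 and 9), C4 (OMe), C5 (O-aryl), C6 (H). Rings B and D are the 4-oxygenated phenyl rings of the ring A and ring C chalcones.
- Checked against the target, the skeletons of the 2-deoxy precursor 6 and of the oxygenated product 8 need no structural correction.
- One point of reasoning is adjusted: during the oxygenation the new oxygen is present as an aryl trifluoroacetate. It is this electron-poor ester, not a chelated phenol, that holds back a second oxygenation.
- Two design changes are made on the way to 6. The pivalate is installed on the aldehyde first, and the double condensation is run with a Lewis acid. A base-mediated condensation of the phenoxide of 4 would be sluggish, and the free bis-phenol would have to be handled and acylated afterwards.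
- Assumption: 5 is prepared in one step from 4 rather than purchased.

## Steps

Step 1
Reactants: 1 3'-hydroxy-4'-methoxyacetophenone; 2 4'-fluoroacetophenone (1.2 equiv)
Product: 3 1-[3-(4-acetylphenoxy)-4-methoxyphenyl]ethan-1-one
Conditions: K2CO3 (2 equiv), DMAc, 120 °C, N2
Reagents that add atoms: none
Why: SNAr by addition–elimination: the phenoxide of 1 attacks the fluorine-bearing carbon of 2, the para acetyl group stabilises the Meisenheimer intermediate, and fluoride leaves; carbonate is too weak a base to make aldol self-condensation of the methyl ketones competitive.

Step 2
Reactants: 4 4-hydroxybenzaldehyde
Product: 5 4-formylphenyl pivalate (4-formylphenyl 2,2-dimethylpropanoate)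
Conditions: PivCl (1.1 equiv), Et3N (1.3 equiv), DMAP (cat.), CH2Cl2, 0 °C to rt
Reagents that add atoms: pivaloyl chloride, CC(C)(C)C(Cl)=O
Why: DMAP-catalysed O-acylation (nucleophilic acyl substitution) of the only hydroxyl group; the aldehyde does not react.

Step 3
Reactants: 3 1-[3-(4-acetylphenoxy)-4-methoxyphenyl]ethan-1-one; 5 4-formylphenyl pivalate (2.4 equiv)
Product: 6 2-deoxy bis-chalcone bis(pivalate), (E)-1-[4-methoxy-3-(4-{(E)-3-[4-(pivaloyloxy)phenyl]prop-2-enoyl}phenoxy)phenyl]-3-[4-(pivaloyloxy)phenyl]prop-2-en-1-one
Conditions: BF3·OEt2 (2.2 equiv), 1,4-dioxane, rt
Reagents that add atoms: none
Why: Twofold Lewis-acid-mediated Claisen–Schmidt condensation: BF3 promotes enolisation of each methyl ketone, activates the aldehyde and takes up the water released, and the aldol dehydrates to the thermodynamically favoured E enone; the non-basic medium is an established way to O-acylated chalcones, so the aryl pivalates should survive.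

Step 4
Reactants: 6 2-deoxy bis-chalcone bis(pivalate)
Product: 8 bis(pivalate) of the target (ring B and ring D oxygens acylated; both C2 phenols free; E,E), via bis(aryl trifluoroacetate) 7 (not isolated)
Conditions: Pd(OAc)2 (10 mol% per ketone), K2S2O8 (4 equiv), TFA/TFAA 9:1, rt to 40 °C; then H2O, aq. NaHCO3
Reagents that add atoms: trifluoroacetic acid, OC(=O)C(F)(F)F
Why: Proposed new method: ketone-directed palladium-catalysed ortho C–H oxygenation is established for aryl alkyl and diaryl ketones (the closest known reaction type) but not for aryl alkenyl ketones, and here it must act twice on a bis-chalcone. In TFA each ketone oxygen binds electrophilic divalent palladium trifluoroacetate, concerted metalation–deprotonation of the ortho C–H gives a five-membered palladacycle, K2S2O8 oxidises it to tetravalent palladium, and C–O reductive elimination releases the aryl trifluoroacetate and divalent palladium; aqueous work-up hydrolyses 7 to the chelated bis-phenol 8. No ring is closed and no stereocentre is formed; the E double bonds take no part and should be retained. In ring C the two ortho C–H bonds are equivalent; in ring A, C2–H is preferred over C6–H because C6 is flanked by the C5 aryloxy group and C2 is also para to that donor oxygen, which favours electrophilic palladation. A second oxygenation is held back because each new ortho trifluoroacetoxy group withdraws electron density and, in ring A, the only remaining ortho site is the hindered C6. The vinylic β C–H, which the ketone can also reach, and the C=C bond are electron-poor and should resist electrophilic palladation and trifluoroacetoxypalladation, and rings B and D are deactivated by the pivalate and the para enone. TFAA keeps the new oxygens acylated in the flask, so no free 2-hydroxychalcone meets acid or oxidant (no flavanone, flavone or aurone closure), and the chalcone has no enolisable α-CH3 to be oxidised.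

Step 5
Reactants: 8 bis(pivalate) of the target
Product: 9 target
Conditions: K2CO3 (6 equiv), MeOH/THF 2:1, 0 °C to rt; then cold 1 M HCl to pH 4–5
Reagents that add atoms: none
Why: Base-mediated transesterification (methanolysis): methoxide attacks each pivaloyl carbonyl and expels a phenoxide stabilised by the para enone, so these hindered esters are activated. Under base the open chalcone phenoxides are the favoured side of the chalcone–flavanone equilibrium and the ring B and ring D phenoxides lower the electrophilicity of the enones, so cold mild acidification should return 9 with both E alkenes intact.

## Compound list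

1 | 3'-hydroxy-4'-methoxyacetophenone | CC(=O)c1ccc(OC)c(O)c1 | starting material
2 | 4'-fluoroacetophenone | CC(=O)c1ccc(F)cc1 | starting material
3 | 1-[3-(4-acetylphenoxy)-4-methoxyphenyl]ethan-1-one | CC(=O)c1ccc(OC)c(Oc2ccc(C(C)=O)cc2)c1 | intermediate
4 | 4-hydroxybenzaldehyde | O=Cc1ccc(O)cc1 | starting material
5 | 4-formylphenyl pivalate | CC(C)(C)C(=O)Oc1ccc(C=O)cc1 | intermediate
6 | 2-deoxy bis-chalcone bis(pivalate), (E)-1-[4-methoxy-3-(4-{(E)-3-[4-(pivaloyloxy)phenyl]prop-2-enoyl}phenoxy)phenyl]-3-[4-(pivaloyloxy)phenyl]prop-2-en-1-one | COc1ccc(C(=O)/C=C/c2ccc(OC(=O)C(C)(C)C)cc2)cc1Oc1ccc(C(=O)/C=C/c2ccc(OC(=O)C(C)(C)C)cc2)cc1 | intermediate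
7 | bis(aryl trifluoroacetate) of 8 (trifluoroacetoxy groups at C2 of ring A and C2 of ring C; formed in the flask) | COc1cc(OC(=O)C(F)(F)F)c(C(=O)/C=C/c2ccc(OC(=O)C(C)(C)C)cc2)cc1Oc1ccc(C(=O)/C=C/c2ccc(OC(=O)C(C)(C)C)cc2)c(OC(=O)C(F)(F)F)c1 | intermediate
8 | bis(pivalate) of the target (ring B and ring D oxygens as 2,2-dimethylpropanoates) | COc1cc(O)c(C(=O)/C=C/c2ccc(OC(=O)C(C)(C)C)cc2)cc1Oc1ccc(C(=O)/C=C/c2ccc(OC(=O)C(C)(C)C)cc2)c(O)c1 | intermediate
9 | (E)-1-[2-hydroxy-5-(3-hydroxy-4-{(E)-3-(4-hydroxyphenyl)prop-2-enoyl}phenoxy)-4-methoxyphenyl]-3-(4-hydroxyphenyl)prop-2-en-1-one | COc1cc(O)c(C(=O)/C=C/c2ccc(O)cc2)cc1Oc1ccc(C(=O)/C=C/c2ccc(O)cc2)c(O)c1 | target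

## Step count and least certain steps

Total step count: 5. Longest linear sequence: 4 (steps 1, 3, 4 and 5; step 2 is a one-step side branch).

For step 4, the key step and the only one marked as a proposed new method, several processes could divert the reaction:
- consumption of the enones in the acidic oxidising medium, by Nazarov-type ring closure of the protonated chalcone onto the electron-rich ring A, by trifluoroacetoxypalladation, or by radical attack from persulfate;
- competing ketone-directed palladation at the vinylic β C–H;
- incomplete second oxygenation, leaving mono-oxygenated material;
- erosion of site control between C2 and C6 of ring A;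
- oxidative biaryl closure across the diaryl ether at higher temperature.

The fallback moves the same oxygenation to the substrate class for which it is established. Bis-acetophenone 3 would be treated with Pd(OAc)2 and K2S2O8 in TFA/TFAA to give, through the bis(trifluoroacetate) of the bis-acetophenone F1 (hydrolysed on work-up), 1-[5-(4-acetyl-3-hydroxyphenoxy)-2-hydroxy-4-methoxyphenyl]ethan-1-one F2. In parallel 4 would be converted with MOMCl and iPr2NEt into 4-(methoxymethoxy)benzaldehyde F3. A classical KOH-mediated Claisen–Schmidt condensation of F2 with F3 in EtOH should give the target's bis(methoxymethyl ether) F4, and HCl in MeOH/THF would remove both MOM groups. This detour sets out from 3 (and 4), bypasses 5 to 8, and returns to the route at 9 with the same number of steps.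

For step 3, the second condensation may stall at the mono-chalcone, or the water released may cause acid-mediated loss of a pivalate, giving mixtures of partly deprotected products. The fallback separates the two tasks. Diketone 3 would be condensed with unprotected 4 under Brønsted acid (SOCl2 in EtOH, HCl formed in situ, rt), conditions that tolerate free phenols, to give the 2-deoxy bis-chalcone bis-phenol F5. Acylation with PivCl, Et3N and DMAP in THF then returns to the route at 6, at the cost of one more linear step.

For step 5, methanolysis of the hindered pivalates may be slow. Prolonged exposure to base could then allow conjugate addition of methoxide, closure of a 2-hydroxychalcone to a flavanone on acidification, or retro-aldol fragmentation. The fallback changes the protecting group for the whole sequence: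
- 4 would be acetylated (Ac2O, pyridine) to 4-formylphenyl acetate F6.
- 3 and F6 would be condensed with BF3·OEt2 as in step 3 to the 2-deoxy bis-chalcone bis(acetate) F7.
- The oxygenation of step 4 would give, through the corresponding bis(aryl trifluoroacetate) F8, the target's bis(acetate) F9.
- The aryl acetates would be cleaved under nearly neutral conditions (NH4OAc, aqueous MeOH, rt).

This detour sets out from 3 and 4 and returns at 9.

For step 1, a single para acetyl group is only a moderate activator, so substitution may be slow and base-mediated aldol self-condensation of the methyl ketones may take over at the temperature required. The fallback replaces addition–elimination by an Ullmann-type ether coupling. Phenol 1 and purchased 4'-bromoacetophenone (CC(=O)c1ccc(Br)cc1) would be coupled with CuI, picolinic acid and K3PO4 in DMSO at 90 °C. It sets out from 1 and returns at 3; no new compound is made on this detour (entry F0).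

## Further compounds

F1 | step 4 | bis(trifluoroacetate) of F2 (not isolated) | CC(=O)c1cc(Oc2ccc(C(C)=O)c(OC(=O)C(F)(F)F)c2)c(OC)cc1OC(=O)C(F)(F)F
F2 | step 4 | 1-[5-(4-acetyl-3-hydroxyphenoxy)-2-hydroxy-4-methoxyphenyl]ethan-1-one | CC(=O)c1cc(Oc2ccc(C(C)=O)c(O)c2)c(OC)cc1O
F3 | step 4 | 4-(methoxymethoxy)benzaldehyde | COCOc1ccc(C=O)cc1
F4 | step 4 | bis(methoxymethyl ether) of the target (ring B and ring D oxygens protected) | COCOc1ccc(/C=C/C(=O)c2cc(Oc3ccc(C(=O)/C=C/c4ccc(OCOC)cc4)c(O)c3)c(OC)cc2O)cc1
F5 | step 3 | 2-deoxy bis-chalcone bis-phenol, (E)-3-(4-hydroxyphenyl)-1-[3-(4-{(E)-3-(4-hydroxyphenyl)prop-2-enoyl}phenoxy)-4-methoxyphenyl]prop-2-en-1-one | COc1ccc(C(=O)/C=C/c2ccc(O)cc2)cc1Oc1ccc(C(=O)/C=C/c2ccc(O)cc2)cc1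
F6 | step 5 | 4-formylphenyl acetate | CC(=O)Oc1ccc(C=O)cc1
F7 | step 5 | 2-deoxy bis-chalcone bis(acetate) | COc1ccc(C(=O)/C=C/c2ccc(OC(C)=O)cc2)cc1Oc1ccc(C(=O)/C=C/c2ccc(OC(C)=O)cc2)cc1
F8 | step 5 | bis(aryl trifluoroacetate) of F9 (not isolated) | COc1cc(OC(=O)C(F)(F)F)c(C(=O)/C=C/c2ccc(OC(C)=O)cc2)cc1Oc1ccc(C(=O)/C=C/c2ccc(OC(C)=O)cc2)c(OC(=O)C(F)(F)F)c1
F9 | step 5 | bis(acetate) of the target (ring B and ring D oxygens acetylated) | COc1cc(O)c(C(=O)/C=C/c2ccc(OC(C)=O)cc2)cc1Oc1ccc(C(=O)/C=C/c2ccc(OC(C)=O)cc2)c(O)c1
F0 | step 1 | none | none
A1 | alternative 1 | 1,1-bis(trimethylsilyloxy)-3-methoxy-4-[3-(methoxymethoxy)-4-(2-methyl-1,3-dioxolan-2-yl)phenoxy]buta-1,3-diene (geometry of the 3,4-double bond not defined) | C[Si](C)(C)OC(O[Si](C)(C)C)=CC(OC)=COc1ccc(C2(C)OCCO2)c(OCOC)c1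
A2 | alternative 1 | (E)-1-[4-(methoxymethoxy)phenyl]pent-1-en-4-yn-3-one | C#CC(=O)/C=C/c1ccc(OCOC)cc1
A3 | alternative 1 | ring A chalcone with free C2 phenol, ring B MOM ether and protected ring C (dioxolane, MOM ether) | COCOc1ccc(/C=C/C(=O)c2cc(Oc3ccc(C4(C)OCCO4)c(OCOC)c3)c(OC)cc2O)cc1
A4 | alternative 2 | 5-(4-formyl-3-hydroxyphenoxy)-2-hydroxy-4-methoxybenzaldehyde | COc1cc(O)c(C=O)cc1Oc1ccc(C=O)c(O)c1
A5 | alternative 2 | tert-butyl(4-ethynylphenoxy)dimethylsilane | C#Cc1ccc(O[Si](C)(C)C(C)(C)C)cc1
A6 | alternative 2 | bis(tert-butyldimethylsilyl ether) of the target (ring B and ring D oxygens silylated) | COc1cc(O)c(C(=O)/C=C/c2ccc(O[Si](C)(C)C(C)(C)C)cc2)cc1Oc1ccc(C(=O)/C=C/c2ccc(O[Si](C)(C)C(C)(C)C)cc2)c(O)c1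
A7 | alternative 3 | (E)-8-(4-acetyl-3-hydroxyphenoxy)-9,9-dimethoxy-1-[4-(prop-2-en-1-yloxy)phenyl]non-1-ene-3,5,7-trione (racemic at C8) | C=CCOc1ccc(/C=C/C(=O)CC(=O)CC(=O)C(Oc2ccc(C(C)=O)c(O)c2)C(OC)OC)cc1
A8 | alternative 3 | ring A chalcone with free C2 and C4 phenols, ring B allyl ether and the ring C 2-hydroxyacetophenone | C=CCOc1ccc(/C=C/C(=O)c2cc(Oc3ccc(C(C)=O)c(O)c3)c(O)cc2O)cc1
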